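**Plan**
- Retrosynthesis: the C2–CO2H bond is cut first (pyrrol-2-yl carbanion synthon + CO2). The four C–Br bonds of the resulting 2,3,4,5-tetrabromo-1-methylpyrrole are cut next, which leads back to 1-methylpyrrole.
- Forward: the pyrrole ring is bought, not built. Exhaustive bromination fills C2–C5, then one α-bromine is replaced by the carboxyl group through cathodic reduction under CO2.
- Enabling feature: in the tetrabromide, ring atoms C2 and C5 (both bonded to N1) are symmetry-equivalent (C2v) and carry the most easily reduced C–Br bonds. C3–Br and C4–Br are less activated.
- One two-electron event therefore fixes the whole pattern N1-Me, C2-CO2H, C3/C4/C5-Br. One bromine is the activating and leaving group and three stay as target substituents, so no helper group has to be removed.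
- Stereochemistry: the target is planar and achiral, so nothing has to be set.

Key step: step 2

Remark: the target SMILES holds no stereocentre, stereogenic axis or double-bond geometry, so "single enantiomer" is taken to mean the one achiral compound.

**Step 1**
Reactants: 1 1-methylpyrrole
Product: 2 2,3,4,5-tetrabromo-1-methylpyrrole
Conditions: NBS (4.1 equiv), THF, −78 °C to rt, Ar, dark; short silica plug, used promptly
Reagents that add atoms: N-bromosuccinimide, O=C1CCC(=O)N1Br
Why: Exhaustive electrophilic aromatic bromination (SEAr) of the π-excessive pyrrole should work because the α positions react first and the β positions follow on warming, while neutral succinimide forms instead of the HBr that would polymerise the ring; no stereocentre is formed.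

**Step 2**
Reactants: 2 2,3,4,5-tetrabromo-1-methylpyrrole, 3 carbon dioxide
Product: 7 3,4,5-tribromo-1-methylpyrrole-2-carboxylic acid, via tribromopyrrolyl σ-radical 4 (not isolated), via tribromopyrrolyl carbanion 5 (not isolated), via bromomagnesium carboxylate 6 (not isolated)
Conditions: undivided cell, Ag cathode, Mg sacrificial anode, n-Bu4NBF4 (0.1 M), DMF, CO2 (1 atm), 0 °C, controlled potential at the first reduction wave of 2, 2.0 F/mol; then 1 M HCl, 0 °C, acid–base extraction
Reagents that add atoms: carbon dioxide (= compound 3), O=C=O
Why: This is a cathodic electrocarboxylation of a heteroaryl bromide with a sacrificial magnesium anode: dissociative electron transfer to 2 cleaves one Cα–Br bond to σ-radical 4, which is reduced at once to σ-carbanion 5 because its reduction potential lies far positive of the working potential; 5 adds to the carbon of dissolved 3 to form the C2–carboxyl bond, Mg2+ from the anode pairs with the carboxylate as 6, and cold dilute acid releases 7. The closest known reaction types are the sacrificial-anode reductive carboxylation of aryl and five-membered heteroaryl bromides and the stepwise, α-first cathodic debromination of perbrominated thiophenes. Site selectivity (C2/C5 over C3/C4) should follow because the developing carbanion is best stabilised next to N1 and beside C3–Br, and since C2 and C5 of C2v-symmetric 2 are equivalent, cleavage at either gives the same product. Selectivity for a single event should follow from a potential gap, since carboxylate 6 has one bromine fewer and a negative charge and should be reduced only at a more negative potential than 2, so holding the cathode at the first wave and stopping at 2 F/mol should spare the other three C–Br bonds. Every ring carbon bears bromine, so there is no C–H to start a halogen dance (α-bromine transfer between 5 and 2 is degenerate), and loss of bromide from 5 would need a prohibitively strained 2,3-pyrrolyne. No ring is closed and no stereocentre is formed.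

**Compound list**
1 | 1-methylpyrrole | Cn1cccc1 | starting material
2 | 2,3,4,5-tetrabromo-1-methylpyrrole | Cn1c(Br)c(Br)c(Br)c1Br | intermediate
3 | carbon dioxide | O=C=O | starting material
4 | 3,4,5-tribromo-1-methylpyrrol-2-yl σ-radical | Cn1c(Br)c(Br)c(Br)[c]1 | intermediate
5 | 3,4,5-tribromo-1-methylpyrrol-2-yl carbanion | Cn1c(Br)c(Br)c(Br)[c-]1 | intermediate
6 | bromomagnesium 3,4,5-tribromo-1-methylpyrrole-2-carboxylate | Cn1c(Br)c(Br)c(Br)c1C(=O)[O-].[Mg+2].[Br-] | intermediate
7 | 3,4,5-tribromo-1-methylpyrrole-2-carboxylic acid | Cn1c(Br)c(Br)c(Br)c1C(=O)O | target

Total step count: 2
Longest linear sequence: 2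

**Steps most likely to fail** (the route holds only two steps, so both are ranked)

1. Step 2.
   - What may go wrong: reduction may run on after the first event, with loss of a further bromine or a second carboxylation at C5. The σ-radical or carbanion may also pick up hydrogen from the medium before it meets CO2. Magnesium salts may passivate the cathode.
   - Fallback (stoichiometric halogen–metal exchange in place of electron transfer): it sets out from 2. Treatment with n-BuLi (1.0 equiv) in THF at −78 °C should exchange one α-bromine and give 3,4,5-tribromo-1-methylpyrrol-2-yllithium F1. Dry CO2 is passed in at −78 °C to give lithium 3,4,5-tribromo-1-methylpyrrole-2-carboxylate F2. Cold 1 M HCl then brings the sequence back to the route at 7.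

2. Step 1.
   - What may go wrong: bromination may stall at the β positions. The electron-rich ring may decompose by oxidation or acid-induced oligomerisation. The light-sensitive perbromide may decay during isolation.
   - Fallback (order reversed, carboxyl carbon first and bromines afterwards on a deactivated, robust ring): it sets out from 1. Uncatalysed Friedel–Crafts acylation with trichloroacetyl chloride in Et2O at rt should give 2,2,2-trichloro-1-(1-methylpyrrol-2-yl)ethanone F3. Excess Br2 in AcOH (rt to 50 °C) should brominate C4, C5 and finally C3 to give 2,2,2-trichloro-1-(3,4,5-tribromo-1-methylpyrrol-2-yl)ethanone F4. Haloform-type cleavage with aqueous NaOH in THF gives sodium 3,4,5-tribromo-1-methylpyrrole-2-carboxylate F5. Acidification with cold dilute HCl comes back to the route at 7.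

**Further compounds**
F1 | step 2 | 3,4,5-tribromo-1-methylpyrrol-2-yllithium | [Li]c1c(Br)c(Br)c(Br)n1C
F2 | step 2 | lithium 3,4,5-tribromo-1-methylpyrrole-2-carboxylate | Cn1c(Br)c(Br)c(Br)c1C(=O)[O-].[Li+]
F3 | step 1 | 2,2,2-trichloro-1-(1-methylpyrrol-2-yl)ethanone | Cn1cccc1C(=O)C(Cl)(Cl)Cl
F4 | step 1 | 2,2,2-trichloro-1-(3,4,5-tribromo-1-methylpyrrol-2-yl)ethanone | Cn1c(Br)c(Br)c(Br)c1C(=O)C(Cl)(Cl)Cl
F5 | step 1 | sodium 3,4,5-tribromo-1-methylpyrrole-2-carboxylate | Cn1c(Br)c(Br)c(Br)c1C(=O)[O-].[Na+]
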